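**Strategy.** The route rests on ring A (C5–C8, C4a, C8a) of the naphthoquinone, where the aroyl carbon on C6 and the CH2 on C7 sit ortho to each other, next to the C5 oxygen. These two carbons are the acyl carbon and the α-carbon of one β-keto ester. In the key step a 1,2,4,5-tetramethoxy-6,7-naphthalyne, released from an ortho-silylaryl triflate, inserts into the CH2–C(=O) bond of an orsellinoyl acetate. The C6–C(=O)Ar and C7–CH2 bonds form in one operation, and the C5 methoxy group steers the acyl group to C6. The acetate arm is then grown into the 4-hydroxy-2-pyranone through a dioxinone, and a global demethylation with air oxidation unveils the 2,5-dihydroxy-1,4-naphthoquinone.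

Key step: step 8

Remark: the target has no stereocentre; it is made as the 2-hydroxy-1,4-naphthoquinone and 4-hydroxy-2-pyranone tautomers drawn in the SMILES.

**Step 1**
Reactants: 1 5-methoxy-1-tetralone
Product: 2 2-hydroxy-5-methoxy-1,4-naphthoquinone
Conditions: O2 (1 atm), t-BuOK, t-BuOH, rt; then aq. HCl
Reagents that add atoms: dioxygen, O=O
Why: Base-mediated autoxidation of a 1-tetralone (enolate hydroperoxidation at C2, then oxidation at the benzylic C4 and aromatisation) should give the 2-hydroxy-1,4-quinone, with the new oxygens fixed at C2 and C4 by the position of the ketone.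

**Step 2**
Reactants: 2 2-hydroxy-5-methoxy-1,4-naphthoquinone
Product: 4 1,2,4,5-tetramethoxynaphthalene, via naphthalenetriol 3 (not isolated)
Conditions: Na2S2O4, n-Bu4NBr (cat.), THF/H2O, rt; then aq. KOH, Me2SO4, rt, under N2
Reagents that add atoms: dimethyl sulfate, COS(=O)(=O)OC
Why: Reductive methylation (dithionite reduction to the hydroquinone, then phase-transfer Williamson O-methylation of all three hydroxyls) should lock ring B as a base-stable 1,2,4-trimethoxy arene.

**Step 3**
Reactants: 4 1,2,4,5-tetramethoxynaphthalene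
Product: 6 4,5,7,8-tetramethoxynaphthalen-2-ol, via aryl boronate 5 (not isolated)
Conditions: [Ir(OMe)(cod)]2 (cat.), dtbpy (cat.), B2pin2, THF, 80 °C; then aq. NaOH, H2O2, 0 °C
Reagents that add atoms: bis(pinacolato)diboron, CC1(C)OB(OC1(C)C)B1OC(C)(C)C(C)(C)O1 (boron in 5 only); hydrogen peroxide, OO
Why: Sterically controlled iridium-catalysed C–H borylation should select C7, the only C–H without an ortho or peri substituent (C3 lies between two methoxy groups, C6 is ortho to one, C8 is peri to one), and oxidation of the C–B bond gives the phenol.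

**Step 4**
Reactants: 6 4,5,7,8-tetramethoxynaphthalen-2-ol
Product: 7 4,5,7,8-tetramethoxynaphthalen-2-yl N-isopropylcarbamate
Conditions: i-PrNCO, Et3N (cat.), CH2Cl2, rt
Reagents that add atoms: isopropyl isocyanate, CC(C)N=C=O
Why: Base-catalysed addition of the phenol to the isocyanate (carbamoylation) should install a strong directing group that can later be removed under mild conditions.

**Step 5**
Reactants: 7 4,5,7,8-tetramethoxynaphthalen-2-yl N-isopropylcarbamate
Product: 10 4,5,7,8-tetramethoxy-3-(trimethylsilyl)naphthalen-2-yl N-isopropylcarbamate, via N-silyl carbamate 8 (not isolated), via N-silyl C-silyl carbamate 9 (not isolated)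
Conditions: TBSOTf, TMEDA, Et2O, 0 °C to rt; n-BuLi, TMEDA, −78 °C; TMSCl, −78 °C to rt; aq. NaHSO4
Reagents that add atoms: tert-butyldimethylsilyl triflate, CC(C)(C)[Si](C)(C)OS(=O)(=O)C(F)(F)F (silicon in 8 and 9 only); chlorotrimethylsilane, C[Si](C)(C)Cl
Why: Directed ortho-metalation of the N-silylated carbamate should occur at the position between the carbamate and the methoxy group, where both direct, and silyl quench followed by acidic loss of the N-silyl group gives the ortho-silyl carbamate.

**Step 6**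
Reactants: 10 4,5,7,8-tetramethoxy-3-(trimethylsilyl)naphthalen-2-yl N-isopropylcarbamate
Product: 12 4,5,7,8-tetramethoxy-3-(trimethylsilyl)naphthalen-2-yl trifluoromethanesulfonate, via silyl naphthol 11 (not isolated)
Conditions: Et2NH, DBU, MeCN, 40 °C; then PhNTf2, rt
Reagents that add atoms: N-phenylbis(trifluoromethanesulfonimide), O=S(=O)(N(c1ccccc1)S(=O)(=O)C(F)(F)F)C(F)(F)F
Why: E1cB cleavage of the secondary carbamate (the isocyanate is trapped by the amine) and triflation of the phenoxide in the same flask should give the ortho-silylaryl triflate without protodesilylation.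

**Step 7**
Reactants: 13 2,4-dimethoxy-6-methylbenzoic acid
Product: 15 tert-butyl 3-(2,4-dimethoxy-6-methylphenyl)-3-oxopropanoate, via acid chloride 14 (not isolated)
Conditions: (COCl)2, DMF (cat.), CH2Cl2, 0 °C to rt; then LiCH2CO2t-Bu (t-BuOAc, LDA, 2.2 equiv), THF, −78 °C
Reagents that add atoms: oxalyl chloride, O=C(Cl)C(=O)Cl (chlorine in 14 only); tert-butyl acetate, CC(=O)OC(C)(C)C
Why: Claisen-type C-acylation of the lithium enolate of tert-butyl acetate by the hindered aroyl chloride should stop at the β-keto ester, which is held as its enolate by the second equivalent of base.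

**Step 8**
Reactants: 12 4,5,7,8-tetramethoxy-3-(trimethylsilyl)naphthalen-2-yl trifluoromethanesulfonate; 15 tert-butyl 3-(2,4-dimethoxy-6-methylphenyl)-3-oxopropanoate
Product: 17 tert-butyl 2-[3-(2,4-dimethoxy-6-methylbenzoyl)-4,5,7,8-tetramethoxynaphthalen-2-yl]acetate, via naphthalyne 16 (not isolated)
Conditions: CsF (2.5 equiv), MeCN, 80 °C
Reagents that add atoms: none
Why: Fluoride attack on silicon and loss of triflate should give naphthalyne 16; the caesium enolate of 15 adds through carbon to C7, the aryne carbon remote from the C5 methoxy group, so that the aryl anion develops at C6 next to the inductively stabilising oxygen. This anion adds to the neighbouring aroyl carbonyl and forms the C6–C(=O) bond in a 4-exo-trig closure to a benzocyclobutenoxide, which opens by retro-aldol cleavage of the former CH–C(=O) bond to an ester-stabilised benzylic anion that is protonated. The closest known reaction type is the acyl-alkylation of arynes with β-keto esters (formal insertion of an aryne into a C–C σ bond), which is established for aryl ketones and for 3-alkoxyarynes with this sense of addition. The only ring closed is the transient four-membered ring, and no stereocentre is formed. The step needs enolate attack at C7, secured by the C5 methoxy group, and attack of the aryl anion on the ketone and not on the ester, secured by the tert-butyl ester; the hindered 2,6-disubstituted aroyl group is the main risk.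

**Step 9**
Reactants: 17 tert-butyl 2-[3-(2,4-dimethoxy-6-methylbenzoyl)-4,5,7,8-tetramethoxynaphthalen-2-yl]acetate
Product: 18 2-[3-(2,4-dimethoxy-6-methylbenzoyl)-4,5,7,8-tetramethoxynaphthalen-2-yl]acetic acid
Conditions: TFA, CH2Cl2, 0 °C to rt
Reagents that add atoms: none
Why: Acidolysis of the tert-butyl ester (E1 loss of isobutene) should free the acid while the methyl ethers and the non-enolisable diaryl ketone stay intact.

**Step 10**
Reactants: 18 2-[3-(2,4-dimethoxy-6-methylbenzoyl)-4,5,7,8-tetramethoxynaphthalen-2-yl]acetic acid; 19 2,2,6-trimethyl-4H-1,3-dioxin-4-one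
Product: 21 6-{3-[3-(2,4-dimethoxy-6-methylbenzoyl)-4,5,7,8-tetramethoxynaphthalen-2-yl]-2-oxopropyl}-2,2-dimethyl-4H-1,3-dioxin-4-one, via acyl imidazolide 20 (not isolated)
Conditions: CDI, THF, rt; then lithium dienolate of 19 (LiHMDS, 3 equiv, THF, −78 °C), −78 to −40 °C; aq. NH4Cl
Reagents that add atoms: 1,1'-carbonyldiimidazole, O=C(n1ccnc1)n1ccnc1 (imidazole in 20 only)
Why: Vinylogous Claisen acylation of the dioxinone dienolate at its γ-carbon by the acyl imidazolide should give the β-keto dioxinone, and the crowded diaryl ketone is too hindered to compete as an electrophile.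

**Step 11**
Reactants: 21 6-{3-[3-(2,4-dimethoxy-6-methylbenzoyl)-4,5,7,8-tetramethoxynaphthalen-2-yl]-2-oxopropyl}-2,2-dimethyl-4H-1,3-dioxin-4-one
Product: 23 6-{[3-(2,4-dimethoxy-6-methylbenzoyl)-4,5,7,8-tetramethoxynaphthalen-2-yl]methyl}-4-hydroxy-2H-pyran-2-one, via acylketene 22 (not isolated)
Conditions: toluene, 110 °C
Reagents that add atoms: none
Why: Thermal retro-hetero-Diels–Alder loss of acetone should give an acylketene that is trapped by the enol oxygen of the neighbouring ketone (lactonisation) to form the 4-hydroxy-2-pyranone.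

**Step 12**
Reactants: 23 6-{[3-(2,4-dimethoxy-6-methylbenzoyl)-4,5,7,8-tetramethoxynaphthalen-2-yl]methyl}-4-hydroxy-2H-pyran-2-one
Product: 25 6-(2,4-dihydroxy-6-methylbenzoyl)-2,5-dihydroxy-7-[(4-hydroxy-2-oxo-2H-pyran-6-yl)methyl]-1,4-naphthoquinone, via naphthalenetetrol 24 (not isolated)
Conditions: BBr3 (excess), CH2Cl2, −78 °C to rt; then H2O, air
Reagents that add atoms: none
Why: Lewis-acid cleavage of all six aryl methyl ethers should give a 1,2,4-trihydroxynaphthalene unit that autoxidises in air during work-up to the 2-hydroxy-1,4-naphthoquinone, which is the target.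

**Compound list**

1 | 5-methoxy-1-tetralone | COc1cccc2C(=O)CCCc12 | starting material
2 | 2-hydroxy-5-methoxy-1,4-naphthoquinone | COc1cccc2C(=O)C(O)=CC(=O)c12 | intermediate
3 | 5-methoxynaphthalene-1,2,4-triol (not isolated) | COc1cccc2c(O)c(O)cc(O)c12 | intermediate
4 | 1,2,4,5-tetramethoxynaphthalene | COc1cccc2c(OC)c(OC)cc(OC)c12 | intermediate
5 | 4,4,5,5-tetramethyl-2-(4,5,7,8-tetramethoxynaphthalen-2-yl)-1,3,2-dioxaborolane (not isolated) | COc1cc(B3OC(C)(C)C(C)(C)O3)cc2c(OC)c(OC)cc(OC)c12 | intermediate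
6 | 4,5,7,8-tetramethoxynaphthalen-2-ol | COc1cc(O)cc2c(OC)c(OC)cc(OC)c12 | intermediate
7 | 4,5,7,8-tetramethoxynaphthalen-2-yl N-isopropylcarbamate | COc1cc(OC(=O)NC(C)C)cc2c(OC)c(OC)cc(OC)c12 | intermediate
8 | 4,5,7,8-tetramethoxynaphthalen-2-yl N-(tert-butyldimethylsilyl)-N-isopropylcarbamate (not isolated) | COc1cc(OC(=O)N(C(C)C)[Si](C)(C)C(C)(C)C)cc2c(OC)c(OC)cc(OC)c12 | intermediate
9 | 4,5,7,8-tetramethoxy-3-(trimethylsilyl)naphthalen-2-yl N-(tert-butyldimethylsilyl)-N-isopropylcarbamate (not isolated) | COc1c([Si](C)(C)C)c(OC(=O)N(C(C)C)[Si](C)(C)C(C)(C)C)cc2c(OC)c(OC)cc(OC)c12 | intermediate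
10 | 4,5,7,8-tetramethoxy-3-(trimethylsilyl)naphthalen-2-yl N-isopropylcarbamate | COc1c([Si](C)(C)C)c(OC(=O)NC(C)C)cc2c(OC)c(OC)cc(OC)c12 | intermediate
11 | 4,5,7,8-tetramethoxy-3-(trimethylsilyl)naphthalen-2-ol (not isolated) | COc1c([Si](C)(C)C)c(O)cc2c(OC)c(OC)cc(OC)c12 | intermediate
12 | 4,5,7,8-tetramethoxy-3-(trimethylsilyl)naphthalen-2-yl trifluoromethanesulfonate | COc1c([Si](C)(C)C)c(OS(=O)(=O)C(F)(F)F)cc2c(OC)c(OC)cc(OC)c12 | intermediate
13 | 2,4-dimethoxy-6-methylbenzoic acid | COc1cc(C)c(C(=O)O)c(OC)c1 | starting material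
14 | 2,4-dimethoxy-6-methylbenzoyl chloride (not isolated) | COc1cc(C)c(C(Cl)=O)c(OC)c1 | intermediate
15 | tert-butyl 3-(2,4-dimethoxy-6-methylphenyl)-3-oxopropanoate | COc1cc(C)c(C(=O)CC(=O)OC(C)(C)C)c(OC)c1 | intermediate
16 | 1,2,4,5-tetramethoxy-6,7-didehydronaphthalene (naphthalyne, not isolated) | COC1=C(OC)C2=CC#CC(OC)=C2C(OC)=C1 | intermediate
17 | tert-butyl 2-[3-(2,4-dimethoxy-6-methylbenzoyl)-4,5,7,8-tetramethoxynaphthalen-2-yl]acetate | COc1cc(C)c(C(=O)c2c(CC(=O)OC(C)(C)C)cc3c(OC)c(OC)cc(OC)c3c2OC)c(OC)c1 | intermediate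
18 | 2-[3-(2,4-dimethoxy-6-methylbenzoyl)-4,5,7,8-tetramethoxynaphthalen-2-yl]acetic acid | COc1cc(C)c(C(=O)c2c(CC(=O)O)cc3c(OC)c(OC)cc(OC)c3c2OC)c(OC)c1 | intermediate
19 | 2,2,6-trimethyl-4H-1,3-dioxin-4-one | CC1=CC(=O)OC(C)(C)O1 | starting material
20 | 2-[3-(2,4-dimethoxy-6-methylbenzoyl)-4,5,7,8-tetramethoxynaphthalen-2-yl]-1-(imidazol-1-yl)ethanone (not isolated) | COc1cc(C)c(C(=O)c2c(CC(=O)n4ccnc4)cc3c(OC)c(OC)cc(OC)c3c2OC)c(OC)c1 | intermediate
21 | 6-{3-[3-(2,4-dimethoxy-6-methylbenzoyl)-4,5,7,8-tetramethoxynaphthalen-2-yl]-2-oxopropyl}-2,2-dimethyl-4H-1,3-dioxin-4-one | COc1cc(C)c(C(=O)c2c(CC(=O)CC4=CC(=O)OC(C)(C)O4)cc3c(OC)c(OC)cc(OC)c3c2OC)c(OC)c1 | intermediate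
22 | 6-[3-(2,4-dimethoxy-6-methylbenzoyl)-4,5,7,8-tetramethoxynaphthalen-2-yl]-3,5-dioxohex-1-en-1-one (acylketene, not isolated) | COc1cc(C)c(C(=O)c2c(CC(=O)CC(=O)C=C=O)cc3c(OC)c(OC)cc(OC)c3c2OC)c(OC)c1 | intermediate
23 | 6-{[3-(2,4-dimethoxy-6-methylbenzoyl)-4,5,7,8-tetramethoxynaphthalen-2-yl]methyl}-4-hydroxy-2H-pyran-2-one | COc1cc(C)c(C(=O)c2c(Cc4cc(O)cc(=O)o4)cc3c(OC)c(OC)cc(OC)c3c2OC)c(OC)c1 | intermediate
24 | 6-{[3-(2,4-dihydroxy-6-methylbenzoyl)-4,5,7,8-tetrahydroxynaphthalen-2-yl]methyl}-4-hydroxy-2H-pyran-2-one (not isolated) | Cc1cc(O)cc(O)c1C(=O)c1c(Cc2cc(O)cc(=O)o2)cc2c(O)c(O)cc(O)c2c1O | intermediate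
25 | 6-(2,4-dihydroxy-6-methylbenzoyl)-2,5-dihydroxy-7-[(4-hydroxy-2-oxo-2H-pyran-6-yl)methyl]-1,4-naphthoquinone | Cc1cc(O)cc(O)c1C(=O)c1c(Cc2cc(O)cc(=O)o2)cc2c(c1O)C(=O)C=C(O)C2=O | target

**Step count and risks**

Total step count: 12. Longest linear sequence: 11 (steps 1–6 and 8–12; step 7 is a one-step branch).

Steps most likely to fail:

1. Step 8. The C6 aryl anion may be protonated before it adds to the doubly ortho-substituted aroyl carbonyl, which would stop the reaction at plain α-arylation, or it may add to the ester carbonyl. The enolate may also add to the wrong aryne carbon. The fallback sets out from 7 and forms the same C6–C(=O) bond by aryllithium acylation. N-silylation and ortho-lithiation as in step 5, followed by inverse addition to acid chloride 14 at −78 °C, should give the N-silyl keto carbamate F1. Acidic work-up removes the silyl group and gives the keto carbamate F2. Et2NH/DBU in MeCN should release the keto naphthol F3, which is triflated in the same flask with PhNTf2 to the keto triflate F4. Palladium-catalysed coupling of F4 with the Reformatsky reagent BrZnCH2CO2t-Bu (Pd(dba)2, Q-Phos, THF, rt to 60 °C) should then give 17, where the route is rejoined.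

2. Step 12. The very electron-rich tetrol 24 may undergo oxidative coupling or other degradation during the uncontrolled aerobic oxidation, and the polymethoxynaphthalene may decompose under BBr3 before demethylation is complete. The fallback sets out from 23 and fixes the quinone oxidation level first. Oxidative demethylation with CAN (MeCN/H2O, 0 °C) should give the robust, electron-poor methoxyquinone F5. The four remaining methyl ethers are then cleaved with BBr3 (CH2Cl2, −78 °C to rt), with the vinylogous ester on the quinone hydrolysed on aqueous work-up, to arrive at 25.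

3. Step 10. Proton transfer from the acidic arylacetyl CH2 of 20 to the dienolate may outrun C-acylation, leading to enolisation and self-condensation. The fallback sets out from 18 and avoids strong base. Oxalyl chloride with catalytic DMF should give the arylacetyl chloride F6. C-acylation of the neutral bis-silyl dienol ether 1-methoxy-1,3-bis(trimethylsilyloxy)buta-1,3-diene (CH2Cl2, −78 °C to rt, aqueous work-up) should give the 3,5-dioxo ester F7. DBU in toluene at 80 °C should then lactonise F7 with loss of methanol to 23, where the route is rejoined (21 is bypassed).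

**Further compounds**

F1 | step 8 | 3-(2,4-dimethoxy-6-methylbenzoyl)-4,5,7,8-tetramethoxynaphthalen-2-yl N-(tert-butyldimethylsilyl)-N-isopropylcarbamate | COc1cc(C)c(C(=O)c2c(OC(=O)N(C(C)C)[Si](C)(C)C(C)(C)C)cc3c(OC)c(OC)cc(OC)c3c2OC)c(OC)c1
F2 | step 8 | 3-(2,4-dimethoxy-6-methylbenzoyl)-4,5,7,8-tetramethoxynaphthalen-2-yl N-isopropylcarbamate | COc1cc(C)c(C(=O)c2c(OC(=O)NC(C)C)cc3c(OC)c(OC)cc(OC)c3c2OC)c(OC)c1
F3 | step 8 | (2,4-dimethoxy-6-methylphenyl)(3-hydroxy-1,5,6,8-tetramethoxynaphthalen-2-yl)methanone | COc1cc(C)c(C(=O)c2c(O)cc3c(OC)c(OC)cc(OC)c3c2OC)c(OC)c1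
F4 | step 8 | 3-(2,4-dimethoxy-6-methylbenzoyl)-4,5,7,8-tetramethoxynaphthalen-2-yl trifluoromethanesulfonate | COc1cc(C)c(C(=O)c2c(OS(=O)(=O)C(F)(F)F)cc3c(OC)c(OC)cc(OC)c3c2OC)c(OC)c1
F5 | step 12 | 6-{[3-(2,4-dimethoxy-6-methylbenzoyl)-4,7-dimethoxy-5,8-dioxo-5,8-dihydronaphthalen-2-yl]methyl}-4-hydroxy-2H-pyran-2-one | COc1cc(C)c(C(=O)c2c(Cc4cc(O)cc(=O)o4)cc3c(c2OC)C(=O)C=C(OC)C3=O)c(OC)c1
F6 | step 10 | 2-[3-(2,4-dimethoxy-6-methylbenzoyl)-4,5,7,8-tetramethoxynaphthalen-2-yl]acetyl chloride | COc1cc(C)c(C(=O)c2c(CC(=O)Cl)cc3c(OC)c(OC)cc(OC)c3c2OC)c(OC)c1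
F7 | step 10 | methyl 6-[3-(2,4-dimethoxy-6-methylbenzoyl)-4,5,7,8-tetramethoxynaphthalen-2-yl]-3,5-dioxohexanoate | COc1cc(C)c(C(=O)c2c(CC(=O)CC(=O)CC(=O)OC)cc3c(OC)c(OC)cc(OC)c3c2OC)c(OC)c1
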